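**Retrosynthetic overview** (germacrane numbering: lactone carbinol C8, ester carbinol C6, tertiary carbinol C4, acetoxymethyl C14 on the C1(10) olefin)
1. Target ⇐ desilylative γ-lactonisation of C8–OH onto the C12 methyl ester (second ring), after acylation of C6–OH with (Z)-2-(acetoxymethyl)but-2-enoic acid.
2. Ten-membered ring (first ring) ⇐ C6–C7 bond (farnesyl C1–C10, the cyclase bond) by intramolecular indium allylation of an acyclic C15 aldehyde/2-(bromomethyl)enoate in water; C6 and C7 are set from C8 and C4.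
3. Seco chain ⇐ Morita–Baylis–Hillman unit (C11–C13) on a C7 aldehyde; C1(10) olefin and C14 by Horner–Wadsworth–Emmons coupling of a glycidol-derived α-phosphono lactone (C8) with the ozonolysis lactol of (S)-linalool (C4); C6 aldehyde from the linalool vinyl group by aldehyde-selective Wacker oxidation.
4. Side-chain acid ⇐ but-2-yn-1-ol by trans-hydrostannation, carboxylation and acetylation.
5. Ring order: carbocycle in step 12, lactone in step 17.

Assumption: the compound is numbered as an 8,12-olide (ester on C6, carbinol at C4, C14 on the C1(10) olefin), so that the biosynthetic ring-closing bond is C6–C7.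

**Route**

Step 1
Reactants: 1 (S)-(+)-linalool
Product: 3 (5S)-5-ethenyl-5-methyloxolan-2-ol (anomer mixture), via ozonide 2 (not isolated)
Conditions: O3 (1.0 equiv, Sudan Red 7B end point), CH2Cl2, −78 °C; then Me2S, −78 °C → rt
Reagents that add atoms: ozone O=[O+][O-]
Why: Ozonolysis with reductive work-up cleaves the electron-rich trisubstituted olefin before the vinyl group, and the hydroxy aldehyde closes to the five-membered lactol while the C4 carbinol centre from linalool is untouched.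

Step 2
Reactants: 4 (2R)-2-{[(4-methoxybenzyl)oxy]methyl}oxirane (PMB ether of (S)-glycidol); 5 triethyl phosphonoacetate
Product: 6 diethyl [(5R)-5-{[(4-methoxybenzyl)oxy]methyl}-2-oxooxolan-3-yl]phosphonate (C3 epimers)
Conditions: NaOEt (1.1 equiv), EtOH, 80 °C; then AcOH
Reagents that add atoms: none
Why: SN2 opening of the epoxide at its CH2 by the phosphonoacetate anion and lactonisation of the resulting alkoxide (phosphonoacetate alkylation) give the α-phosphono lactone without touching the stereocentre that becomes C8.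

Step 3
Reactants: 3 (5S)-5-ethenyl-5-methyloxolan-2-ol; 6 diethyl [(5R)-5-{[(4-methoxybenzyl)oxy]methyl}-2-oxooxolan-3-yl]phosphonate
Product: 7 (3E,5R)-3-[(4S)-4-hydroxy-4-methylhex-5-en-1-ylidene]-5-{[(4-methoxybenzyl)oxy]methyl}oxolan-2-one
Conditions: LiCl, DBU, MeCN, rt
Reagents that add atoms: none
Why: Horner–Wadsworth–Emmons olefination (Masamune–Roush conditions) on the open hydroxy-aldehyde form of the lactol gives the E-alkylidene lactone, which fixes the C1(10) geometry (C2 chain cis to the future C9 CH2), and the weak base keeps the tertiary alcohol protonated so that oxa-Michael closure is suppressed.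

Step 4
Reactants: 7 (3E,5R)-3-[(4S)-4-hydroxy-4-methylhex-5-en-1-ylidene]-5-{[(4-methoxybenzyl)oxy]methyl}oxolan-2-one
Product: 8 (2R,4E,8S)-4-(hydroxymethyl)-1-[(4-methoxybenzyl)oxy]-8-methyldeca-4,9-diene-2,8-diol
Conditions: i-Bu2AlH (4.5 equiv), CH2Cl2, −78 → 0 °C; aq. KNaC4H4O6
Reagents that add atoms: none
Why: 1,2-Reduction of the α-alkylidene lactone by the aluminium hydride gives the allylic 1,4-diol with the olefin geometry retained and no new stereocentre.

Step 5
Reactants: 8 (2R,4E,8S)-4-(hydroxymethyl)-1-[(4-methoxybenzyl)oxy]-8-methyldeca-4,9-diene-2,8-diol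
Product: 9 (2R,4E,8S)-4-(acetoxymethyl)-1-[(4-methoxybenzyl)oxy]-8-methyldeca-4,9-diene-2,8-diol
Conditions: AcCl (1.05 equiv), 2,4,6-collidine, CH2Cl2, −78 °C
Reagents that add atoms: acetyl chloride CC(Cl)=O
Why: Kinetically controlled acylation acetylates the primary allylic hydroxyl in preference to the secondary and tertiary ones and so installs the C14 acetate of the target.

Step 6
Reactants: 9 (2R,4E,8S)-4-(acetoxymethyl)-1-[(4-methoxybenzyl)oxy]-8-methyldeca-4,9-diene-2,8-diol
Product: 10 (2R,4E,8S)-4-(acetoxymethyl)-2-{[tert-butyl(dimethyl)silyl]oxy}-1-[(4-methoxybenzyl)oxy]-8-methyldeca-4,9-dien-8-ol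
Conditions: TBSCl, imidazole, DMF, rt
Reagents that add atoms: tert-butyldimethylsilyl chloride CC(C)(C)[Si](C)(C)Cl
Why: Silyl ether protection of the secondary hydroxyl (future C8–OH) proceeds while the hindered tertiary C4 hydroxyl does not react.

Step 7
Reactants: 10 (2R,4E,8S)-4-(acetoxymethyl)-2-{[tert-butyl(dimethyl)silyl]oxy}-1-[(4-methoxybenzyl)oxy]-8-methyldeca-4,9-dien-8-ol
Product: 11 (2R,4E,8S)-4-(acetoxymethyl)-2-{[tert-butyl(dimethyl)silyl]oxy}-8-methyldeca-4,9-diene-1,8-diol
Conditions: DDQ, CH2Cl2/pH 7 buffer, 0 °C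
Reagents that add atoms: none
Why: Oxidative cleavage of the 4-methoxybenzyl ether by DDQ is neutral and leaves the silyl ether, the acetate and the olefins intact.

Step 8
Reactants: 11 (2R,4E,8S)-4-(acetoxymethyl)-2-{[tert-butyl(dimethyl)silyl]oxy}-8-methyldeca-4,9-diene-1,8-diol
Product: 12 (2R,4E,8S)-4-(acetoxymethyl)-2-{[tert-butyl(dimethyl)silyl]oxy}-8-hydroxy-8-methyldeca-4,9-dienal
Conditions: TEMPO (10 mol %), PhI(OAc)2, CH2Cl2, rt
Reagents that add atoms: none
Why: Oxoammonium (TEMPO) oxidation converts the primary alcohol to the aldehyde under neutral conditions, which avoids epimerisation of the α-silyloxy centre, and the tertiary alcohol cannot be oxidised.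

Step 9
Reactants: 12 (2R,4E,8S)-4-(acetoxymethyl)-2-{[tert-butyl(dimethyl)silyl]oxy}-8-hydroxy-8-methyldeca-4,9-dienal; 13 methyl acrylate
Product: 14 methyl (4R,6E,10S)-6-(acetoxymethyl)-4-{[tert-butyl(dimethyl)silyl]oxy}-3,10-dihydroxy-10-methyl-2-methylidenedodeca-6,11-dienoate (C3 epimers)
Conditions: methyl acrylate (10 equiv), DABCO (1 equiv), MeOH (3 equiv), rt, 3 d
Reagents that add atoms: none
Why: The Morita–Baylis–Hillman reaction of the inductively activated α-silyloxy aldehyde attaches C11–C13, and the new carbinol centre may be a mixture because it is erased in step 11.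

Step 10
Reactants: 14 methyl (4R,6E,10S)-6-(acetoxymethyl)-4-{[tert-butyl(dimethyl)silyl]oxy}-3,10-dihydroxy-10-methyl-2-methylidenedodeca-6,11-dienoate
Product: 15 methyl (4R,6E,10S)-6-(acetoxymethyl)-4-{[tert-butyl(dimethyl)silyl]oxy}-3,10-dihydroxy-10-methyl-2-methylidene-12-oxododec-6-enoate (C3 epimers)
Conditions: PdCl2(PhCN)2 (12 mol %), CuCl2·2H2O (12 mol %), AgNO2 (6 mol %), t-BuOH/MeNO2 15:1, O2 (1 atm), rt
Reagents that add atoms: dioxygen O=O
Why: The nitrite-modified Wacker oxidation is aldehyde-selective for a terminal olefin next to a quaternary oxygen-bearing carbon, only the monosubstituted vinyl group reacts, and no stereocentre is affected.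

Step 11
Reactants: 15 methyl (4R,6E,10S)-6-(acetoxymethyl)-4-{[tert-butyl(dimethyl)silyl]oxy}-3,10-dihydroxy-10-methyl-2-methylidene-12-oxododec-6-enoate
Product: 16 methyl (2Z,4R,6E,10S)-6-(acetoxymethyl)-2-(bromomethyl)-4-{[tert-butyl(dimethyl)silyl]oxy}-10-hydroxy-10-methyl-12-oxododeca-2,6-dienoate
Conditions: NBS, Me2S, CH2Cl2, −20 → 0 °C
Reagents that add atoms: N-bromosuccinimide O=C1CCC(=O)N1Br
Why: Corey–Kim-type activation of the allylic carbinol as its alkoxysulfonium salt and SN2′ attack of bromide give the favoured (Z)-2-(bromomethyl) enoate (C8 chain cis to CH2Br), tolerate the aldehyde, and remove the C7 carbinol centre.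

Step 12
Reactants: 16 methyl (2Z,4R,6E,10S)-6-(acetoxymethyl)-2-(bromomethyl)-4-{[tert-butyl(dimethyl)silyl]oxy}-10-hydroxy-10-methyl-12-oxododeca-2,6-dienoate
Product: 18 methyl 2-[(1R,2R,4S,7E,10R)-8-(acetoxymethyl)-10-{[tert-butyl(dimethyl)silyl]oxy}-2,4-dihydroxy-4-methylcyclodec-7-en-1-yl]prop-2-enoate, via allylindium species 17 (not isolated)
Conditions: In powder (3 equiv), THF/H2O 1:1, 2 mM (slow addition of 16 over 12 h), rt
Reagents that add atoms: none
Why: Proposed new method: an indium Barbier closure of a ten-membered ring is not described, but the allylindium from the (Z)-2-(bromomethyl) enoate should add through its γ-carbon (C7) to the aldehyde in a chair six-membered transition state in which the Z geometry gives the syn C6/C7 pair, the C8–H lies in the olefin plane (allylic 1,3-strain) with the bulky silyloxy group anti to the incoming aldehyde so that the new bond forms anti to C8–O, and the free C4 hydroxyl chelates indium with the aldehyde oxygen to favour the 1,3-anti C4/C6 diol, so that all three elements lead to the diastereomer needed; this is the C6–C7 (farnesyl C1–C10) bond of the cyclase, and the closest known reaction type is the intramolecular Barbier/Nozaki–Hiyama allylation of 2-(bromomethyl)acrylates onto aldehydes (CrCl2 or Zn for ten-membered germacranolide rings, indium in water for five- to seven-membered rings).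

Step 13
Reactants: 19 but-2-yn-1-ol
Product: 20 (2Z)-2-(tributylstannyl)but-2-en-1-ol
Conditions: Bu3SnH (1.1 equiv), [Cp*RuCl]4 (1.25 mol %), CH2Cl2, rt
Reagents that add atoms: tributyltin hydride CCCC[SnH](CCCC)CCCC
Why: The [Cp*RuCl]4-catalysed trans-hydrostannation is directed by the free hydroxyl to the proximal alkyne carbon and adds H and Sn anti, so the methyl group ends up cis to tin.

Step 14
Reactants: 20 (2Z)-2-(tributylstannyl)but-2-en-1-ol
Product: 22 (2Z)-2-(hydroxymethyl)but-2-enoic acid, via dilithio species 21 (not isolated)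
Conditions: MeLi (2.2 equiv), THF, −78 → 0 °C; CO2 (g), −78 °C; aq. HCl
Reagents that add atoms: carbon dioxide O=C=O
Why: Tin–lithium exchange occurs with retention of olefin geometry and carboxylation of the vinyllithium gives the angelate-type (Z) acid with methyl cis to the carboxyl group.

Step 15
Reactants: 22 (2Z)-2-(hydroxymethyl)but-2-enoic acid
Product: 24 (2Z)-2-(acetoxymethyl)but-2-enoic acid, via mixed anhydride 23 (not isolated)
Conditions: Ac2O (2.5 equiv), pyridine, 0 °C → rt; then H2O/THF, rt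
Reagents that add atoms: acetic anhydride CC(=O)OC(C)=O
Why: O-Acetylation of the primary alcohol is accompanied by mixed-anhydride formation at the carboxyl group, which is hydrolysed at the acetyl carbonyl on aqueous work-up while the alkyl acetate and the olefin geometry stay.

Step 16
Reactants: 18 methyl 2-[(1R,2R,4S,7E,10R)-8-(acetoxymethyl)-10-{[tert-butyl(dimethyl)silyl]oxy}-2,4-dihydroxy-4-methylcyclodec-7-en-1-yl]prop-2-enoate; 24 (2Z)-2-(acetoxymethyl)but-2-enoic acid
Product: 26 methyl 2-[(1R,2R,4S,7E,10R)-8-(acetoxymethyl)-2-{[(2Z)-2-(acetoxymethyl)but-2-enoyl]oxy}-10-{[tert-butyl(dimethyl)silyl]oxy}-4-hydroxy-4-methylcyclodec-7-en-1-yl]prop-2-enoate, via mixed anhydride 25 (not isolated)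
Conditions: 24 (1.5 equiv), 2,4,6-Cl3C6H2COCl, Et3N, toluene, rt, 1 h; then 18, DMAP (0.2 equiv), 40 °C
Reagents that add atoms: none
Why: Yamaguchi esterification acylates the secondary C6 hydroxyl (the tertiary C4 hydroxyl is inert), and the preformed mixed anhydride with little DMAP is the established way to transfer angelate-type acids without Z to E isomerisation.

Step 17
Reactants: 26 methyl 2-[(1R,2R,4S,7E,10R)-8-(acetoxymethyl)-2-{[(2Z)-2-(acetoxymethyl)but-2-enoyl]oxy}-10-{[tert-butyl(dimethyl)silyl]oxy}-4-hydroxy-4-methylcyclodec-7-en-1-yl]prop-2-enoate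
Product: 28 [(3aS,4R,6S,9E,11aR)-10-(acetoxymethyl)-6-hydroxy-6-methyl-3-methylidene-2-oxo-2,3,3a,4,5,6,7,8,11,11a-decahydrocyclodeca[b]furan-4-yl] (2Z)-2-(acetoxymethyl)but-2-enoate (CNP0280960.1), via hydroxy ester 27 (not isolated)
Conditions: HF·pyridine, pyridine/THF, 0 °C → rt; then PPTS (10 mol %), CH2Cl2, rt
Reagents that add atoms: none
Why: Fluoride-mediated desilylation frees the C8 hydroxyl, which closes onto the C12 methyl ester (γ-lactonisation) to the trans-fused α-methylene lactone without affecting the C7 and C8 centres set earlier.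

**Compound list**
1 | (S)-(+)-linalool | C=C[C@@](C)(O)CCC=C(C)C | starting material
2 | 3-[(3S)-3-hydroxy-3-methylpent-4-en-1-yl]-5,5-dimethyl-1,2,4-trioxolane (ozonide) | C=C[C@@](C)(O)CCC1OOC(C)(C)O1 | intermediate
3 | (5S)-5-ethenyl-5-methyloxolan-2-ol | OC1CC[C@](C)(O1)C=C | intermediate
4 | (2R)-2-{[(4-methoxybenzyl)oxy]methyl}oxirane | COc1ccc(COC[C@H]2CO2)cc1 | starting material
5 | triethyl phosphonoacetate | CCOC(=O)CP(=O)(OCC)OCC | starting material
6 | diethyl [(5R)-5-{[(4-methoxybenzyl)oxy]methyl}-2-oxooxolan-3-yl]phosphonate | CCOP(=O)(OCC)C1C[C@H](COCc2ccc(OC)cc2)OC1=O | intermediate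
7 | (3E,5R)-3-[(4S)-4-hydroxy-4-methylhex-5-en-1-ylidene]-5-{[(4-methoxybenzyl)oxy]methyl}oxolan-2-one | C=C[C@@](C)(O)CC/C=C1\C[C@H](COCc2ccc(OC)cc2)OC1=O | intermediate
8 | (2R,4E,8S)-4-(hydroxymethyl)-1-[(4-methoxybenzyl)oxy]-8-methyldeca-4,9-diene-2,8-diol | C=C[C@@](C)(O)CC/C=C(CO)\C[C@@H](O)COCc1ccc(OC)cc1 | intermediate
9 | (2R,4E,8S)-4-(acetoxymethyl)-1-[(4-methoxybenzyl)oxy]-8-methyldeca-4,9-diene-2,8-diol | C=C[C@@](C)(O)CC/C=C(COC(C)=O)\C[C@@H](O)COCc1ccc(OC)cc1 | intermediate
10 | (2R,4E,8S)-4-(acetoxymethyl)-2-{[tert-butyl(dimethyl)silyl]oxy}-1-[(4-methoxybenzyl)oxy]-8-methyldeca-4,9-dien-8-ol | C=C[C@@](C)(O)CC/C=C(COC(C)=O)\C[C@@H](O[Si](C)(C)C(C)(C)C)COCc1ccc(OC)cc1 | intermediate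
11 | (2R,4E,8S)-4-(acetoxymethyl)-2-{[tert-butyl(dimethyl)silyl]oxy}-8-methyldeca-4,9-diene-1,8-diol | C=C[C@@](C)(O)CC/C=C(COC(C)=O)\C[C@@H](O[Si](C)(C)C(C)(C)C)CO | intermediate
12 | (2R,4E,8S)-4-(acetoxymethyl)-2-{[tert-butyl(dimethyl)silyl]oxy}-8-hydroxy-8-methyldeca-4,9-dienal | C=C[C@@](C)(O)CC/C=C(COC(C)=O)\C[C@@H](O[Si](C)(C)C(C)(C)C)C=O | intermediate
13 | methyl acrylate | C=CC(=O)OC | starting material
14 | methyl (4R,6E,10S)-6-(acetoxymethyl)-4-{[tert-butyl(dimethyl)silyl]oxy}-3,10-dihydroxy-10-methyl-2-methylidenedodeca-6,11-dienoate (C3 epimers) | C=C[C@@](C)(O)CC/C=C(COC(C)=O)\C[C@@H](O[Si](C)(C)C(C)(C)C)C(O)C(=C)C(=O)OC | intermediate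
15 | methyl (4R,6E,10S)-6-(acetoxymethyl)-4-{[tert-butyl(dimethyl)silyl]oxy}-3,10-dihydroxy-10-methyl-2-methylidene-12-oxododec-6-enoate (C3 epimers) | O=CC[C@@](C)(O)CC/C=C(COC(C)=O)\C[C@@H](O[Si](C)(C)C(C)(C)C)C(O)C(=C)C(=O)OC | intermediate
16 | methyl (2Z,4R,6E,10S)-6-(acetoxymethyl)-2-(bromomethyl)-4-{[tert-butyl(dimethyl)silyl]oxy}-10-hydroxy-10-methyl-12-oxododeca-2,6-dienoate | O=CC[C@@](C)(O)CC/C=C(COC(C)=O)\C[C@@H](O[Si](C)(C)C(C)(C)C)/C=C(\CBr)C(=O)OC | intermediate
17 | allylindium species from 16 (drawn as the monomeric dibromide) | O=CC[C@@](C)(O)CC/C=C(COC(C)=O)\C[C@@H](O[Si](C)(C)C(C)(C)C)/C=C(\C[In](Br)Br)C(=O)OC | intermediate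
18 | methyl 2-[(1R,2R,4S,7E,10R)-8-(acetoxymethyl)-10-{[tert-butyl(dimethyl)silyl]oxy}-2,4-dihydroxy-4-methylcyclodec-7-en-1-yl]prop-2-enoate | CC(C)(C)[Si](C)(C)O[C@@H]1C/C(COC(C)=O)=C\CC[C@](C)(O)C[C@@H](O)[C@H]1C(=C)C(=O)OC | intermediate
19 | but-2-yn-1-ol | CC#CCO | starting material
20 | (2Z)-2-(tributylstannyl)but-2-en-1-ol | C/C=C(/CO)[Sn](CCCC)(CCCC)CCCC | intermediate
21 | lithium (2E)-2-lithiobut-2-en-1-olate | C/C=C(/CO[Li])[Li] | intermediate
22 | (2Z)-2-(hydroxymethyl)but-2-enoic acid | C/C=C(/CO)C(O)=O | intermediate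
23 | acetic (2Z)-2-(acetoxymethyl)but-2-enoic anhydride | C/C=C(/COC(C)=O)C(=O)OC(C)=O | intermediate
24 | (2Z)-2-(acetoxymethyl)but-2-enoic acid | C/C=C(/COC(C)=O)C(O)=O | intermediate
25 | (2Z)-2-(acetoxymethyl)but-2-enoic 2,4,6-trichlorobenzoic anhydride | C/C=C(/COC(C)=O)C(=O)OC(=O)c1c(Cl)cc(Cl)cc1Cl | intermediate
26 | methyl 2-[(1R,2R,4S,7E,10R)-8-(acetoxymethyl)-2-{[(2Z)-2-(acetoxymethyl)but-2-enoyl]oxy}-10-{[tert-butyl(dimethyl)silyl]oxy}-4-hydroxy-4-methylcyclodec-7-en-1-yl]prop-2-enoate | CC(C)(C)[Si](C)(C)O[C@@H]1C/C(COC(C)=O)=C\CC[C@](C)(O)C[C@@H](OC(=O)/C(=C\C)COC(C)=O)[C@H]1C(=C)C(=O)OC | intermediate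
27 | methyl 2-[(1S,2R,4S,7E,10R)-8-(acetoxymethyl)-2-{[(2Z)-2-(acetoxymethyl)but-2-enoyl]oxy}-4,10-dihydroxy-4-methylcyclodec-7-en-1-yl]prop-2-enoate | O[C@@H]1C/C(COC(C)=O)=C\CC[C@](C)(O)C[C@@H](OC(=O)/C(=C\C)COC(C)=O)[C@H]1C(=C)C(=O)OC | intermediate
28 | [(3aS,4R,6S,9E,11aR)-10-(acetoxymethyl)-6-hydroxy-6-methyl-3-methylidene-2-oxo-2,3,3a,4,5,6,7,8,11,11a-decahydrocyclodeca[b]furan-4-yl] (2Z)-2-(acetoxymethyl)but-2-enoate | C=C1C(=O)O[C@@H]2C/C(COC(C)=O)=C\CC[C@](C)(O)C[C@@H](OC(=O)/C(=C\C)COC(C)=O)[C@@H]12 | target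

**Step count**
Total: 17 steps (13 in the main line, 1 for the phosphono lactone, 3 for the side-chain acid).
Longest linear sequence: 13 steps from (S)-linalool (steps 1, 3–12, 16, 17).

**Three steps most likely to fail**

Step 12 (ring closure). Risks are oligomerisation or protonolysis of the allylindium at the dilution needed for a ten-membered ring, and erosion of the C7/C8 facial selectivity. The fallback sets out from 15 and closes the ring with boron instead of a reducing metal. Acetylation of the allylic carbinol (Ac2O, pyridine, 0 °C) gives the allylic acetate F1. Copper-catalysed SN2′ borylation (B2pin2, CuCl, KOAc, DMF, rt) gives the allyl boronate F2 with the C8 chain cis to CH2B. Sc(OTf)3 (10 mol %) in CH2Cl2 at −78 °C and 1 mM then triggers an intramolecular allylboration through a closed chair transition state, which transfers the olefin geometry to the syn C6/C7 pair. Aqueous work-up of the borate returns to 18.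

Step 10 (aldehyde-selective Wacker oxidation). The free tertiary allylic alcohol may give the methyl ketone, allylic transposition or dehydration of the β-hydroxy aldehyde. The fallback sets out from 14. Hydroboration of the vinyl group with 9-BBN (4 equiv, THF, 0 °C → rt; the two hydroxyls consume reagent) and oxidation with NaBO3·4H2O give the primary alcohol F3. TEMPO/PhI(OAc)2 then oxidises only the primary hydroxyl and returns to 15.

Step 16 (esterification). The activated (Z)-acid can isomerise to the E form or undergo SN2′ scrambling with DMAP, and the C6 hydroxyl can lactonise onto the C12 ester under base. The fallback builds the ester by carbonylation, sets out from stannane 20 and alcohol 18, and returns at 26. Iododestannylation of 20 (I2, CH2Cl2, 0 °C) gives (Z)-2-iodobut-2-en-1-ol F4. Acetylation (Ac2O, pyridine) gives (Z)-2-iodobut-2-en-1-yl acetate F5. Alkoxycarbonylation of F5 (3 equiv) with 18 as the alcohol (Pd(OAc)2 5 mol %, PPh3 10 mol %, CO 5 bar, Et3N, DMF, 50 °C) forms the C6 ester through an acyl–palladium species that keeps the olefin geometry and never exposes an activated acrylic acid derivative to a nucleophilic catalyst.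

**Further compounds**
F1 | step 12 | methyl (4R,6E,10S)-3-acetoxy-6-(acetoxymethyl)-4-{[tert-butyl(dimethyl)silyl]oxy}-10-hydroxy-10-methyl-2-methylidene-12-oxododec-6-enoate (C3 epimers) | O=CC[C@@](C)(O)CC/C=C(COC(C)=O)\C[C@@H](O[Si](C)(C)C(C)(C)C)C(OC(C)=O)C(=C)C(=O)OC
F2 | step 12 | methyl (2E,4R,6E,10S)-6-(acetoxymethyl)-4-{[tert-butyl(dimethyl)silyl]oxy}-10-hydroxy-10-methyl-12-oxo-2-[(4,4,5,5-tetramethyl-1,3,2-dioxaborolan-2-yl)methyl]dodeca-2,6-dienoate | O=CC[C@@](C)(O)CC/C=C(COC(C)=O)\C[C@@H](O[Si](C)(C)C(C)(C)C)/C=C(\CB1OC(C)(C)C(C)(C)O1)C(=O)OC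
F3 | step 10 | methyl (4R,6E,10S)-6-(acetoxymethyl)-4-{[tert-butyl(dimethyl)silyl]oxy}-3,10,12-trihydroxy-10-methyl-2-methylidenedodec-6-enoate (C3 epimers) | OCC[C@@](C)(O)CC/C=C(COC(C)=O)\C[C@@H](O[Si](C)(C)C(C)(C)C)C(O)C(=C)C(=O)OC
F4 | step 16 | (2Z)-2-iodobut-2-en-1-ol | C/C=C(/CO)I
F5 | step 16 | (2Z)-2-iodobut-2-en-1-yl acetate | C/C=C(/COC(C)=O)I
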